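The dihydropyran ring C of the isoflavan is cut at O1–C2 and C3–C4. The key step exploits the ortho relation of O1 (on C8a) and C4 (on C4a) on ring A, which makes ring A a latent ortho-quinone methide. It also exploits the position of C3, the only stereocenter, next to C2: at the acid oxidation level C3 is an enolate carbon. One carbene-catalysed formal [4+2] annulation joins the two halves, closes the last ring as a lactone and sets C3. Its precursors are a fluoride-triggered silyloxybenzyl bromide carrying the prenyl group and the acyl imidazole of the chromene-fused ring B acetic acid. Carbonyl removal and deallylation follow.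

Key step: step 11

Assumption: atom numbers are those of the chromane skeleton (O1, C2, C3, C4, C4a to C8a) and the target is 3R; the triazolium enantiomer named is the one expected from the usual facial model, and its antipode would be used if a model run shows the opposite sense.

Step 1
Reactants: 1 2,4-dihydroxybenzaldehyde; 2 3-methylbut-2-enal
Product: 3 5-hydroxy-2,2-dimethyl-2H-chromene-6-carbaldehyde
Conditions: pyridine, 140 °C, sealed tube
Reagents that add atoms: none
Why: Condensation of the enal at C3 of 1 (the position between the two oxygens, activated by the hydrogen-bonded formyl group), dehydration and oxa-6π electrocyclisation should give the angular chromene (chromenylation of a phenol with an enal).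

Step 2
Reactants: 3 5-hydroxy-2,2-dimethyl-2H-chromene-6-carbaldehyde
Product: 4 5-(allyloxy)-2,2-dimethyl-2H-chromene-6-carbaldehyde
Conditions: allyl bromide, K2CO3, DMF, 50 °C
Reagents that add atoms: allyl bromide, C=CCBr
Why: Williamson etherification of the chelated phenol, which needs a dipolar solvent and gentle warming, should protect it with a group that later survives fluoride, hydride and Lewis acid.

Step 3
Reactants: 4 5-(allyloxy)-2,2-dimethyl-2H-chromene-6-carbaldehyde
Product: 5 2-[5-(allyloxy)-2,2-dimethyl-2H-chromen-6-yl]acetonitrile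
Conditions: TosMIC, KOtBu, DME, −40 °C; then MeOH, reflux
Reagents that add atoms: tosylmethyl isocyanide (TosMIC), Cc1ccc(cc1)S(=O)(=O)C[N+]#[C-]
Why: Van Leusen reductive cyanation should turn the aldehyde into the nitrile with one more carbon by addition of the TosMIC anion, loss of sulfinate and methanolytic deformylation.

Step 4
Reactants: 5 2-[5-(allyloxy)-2,2-dimethyl-2H-chromen-6-yl]acetonitrile
Product: 6 2-[5-(allyloxy)-2,2-dimethyl-2H-chromen-6-yl]acetic acid
Conditions: KOH, EtOH/H2O, reflux; then 1 M HCl, 0 °C, to pH 3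
Reagents that add atoms: water, O; potassium hydroxide, [K+].[OH-]
Why: Alkaline nitrile hydrolysis should give the arylacetic acid, the chromene and the allyl ether being stable to base.

Step 5
Reactants: 6 2-[5-(allyloxy)-2,2-dimethyl-2H-chromen-6-yl]acetic acid
Product: 7 2-[5-(allyloxy)-2,2-dimethyl-2H-chromen-6-yl]-1-(1H-imidazol-1-yl)ethan-1-one
Conditions: 1,1'-carbonyldiimidazole, THF, rt; used without chromatography
Reagents that add atoms: 1,1'-carbonyldiimidazole (CDI), O=C(n1ccnc1)n1ccnc1
Why: Acyl transfer from CDI with loss of carbon dioxide and imidazole should give the acyl imidazole, an acyl donor reactive enough to acylate a carbene catalyst.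

Step 6
Reactants: 1 2,4-dihydroxybenzaldehyde; 8 1-bromo-3-methylbut-2-ene (prenyl bromide)
Product: 9 2,4-dihydroxy-3-(3-methylbut-2-en-1-yl)benzaldehyde
Conditions: KOH (10 % aq.), 0 °C to rt
Reagents that add atoms: none
Why: Direct C-prenylation of the phenoxide in water, which favours C- over O-alkylation, should take place at C3, the carbon activated by both oxygens.

Step 7
Reactants: 9 2,4-dihydroxy-3-(3-methylbut-2-en-1-yl)benzaldehyde
Product: 10 4-(allyloxy)-2-hydroxy-3-(3-methylbut-2-en-1-yl)benzaldehyde
Conditions: allyl bromide (1.05 equiv), K2CO3, acetone, rt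
Reagents that add atoms: allyl bromide, C=CCBr
Why: Williamson etherification should be selective for the 4-hydroxyl because the 2-hydroxyl is held in a hydrogen bond to the formyl group.

Step 8
Reactants: 10 4-(allyloxy)-2-hydroxy-3-(3-methylbut-2-en-1-yl)benzaldehyde
Product: 11 4-(allyloxy)-2-[(tert-butyldimethylsilyl)oxy]-3-(3-methylbut-2-en-1-yl)benzaldehyde
Conditions: TBSCl, imidazole, DMAP (cat.), DMF, 40 °C
Reagents that add atoms: tert-butyldimethylsilyl chloride (TBSCl), CC(C)(C)[Si](C)(C)Cl
Why: Silylation of the remaining phenol should install the fluoride-labile trigger on the oxygen that becomes O1.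

Step 9
Reactants: 11 4-(allyloxy)-2-[(tert-butyldimethylsilyl)oxy]-3-(3-methylbut-2-en-1-yl)benzaldehyde
Product: 12 {4-(allyloxy)-2-[(tert-butyldimethylsilyl)oxy]-3-(3-methylbut-2-en-1-yl)phenyl}methanol
Conditions: NaBH4, MeOH/THF, −10 °C, short reaction time; aq. NH4Cl
Reagents that add atoms: none
Why: Borohydride reduction of the aldehyde should give the benzylic alcohol, the low temperature and quick buffered quench keeping the silyl group from migrating to the new alkoxide.

Step 10
Reactants: 12 {4-(allyloxy)-2-[(tert-butyldimethylsilyl)oxy]-3-(3-methylbut-2-en-1-yl)phenyl}methanol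
Product: 13 [3-(allyloxy)-6-(bromomethyl)-2-(3-methylbut-2-en-1-yl)phenoxy](tert-butyl)dimethylsilane
Conditions: CBr4, PPh3, CH2Cl2, 0 °C; quick filtration through silica, used at once
Reagents that add atoms: carbon tetrabromide, BrC(Br)(Br)Br
Why: Appel bromination under neutral conditions should give the electron-rich benzylic bromide without touching the silyl ether or the alkenes.

Step 11
Reactants: 7 2-[5-(allyloxy)-2,2-dimethyl-2H-chromen-6-yl]-1-(1H-imidazol-1-yl)ethan-1-one; 13 [3-(allyloxy)-6-(bromomethyl)-2-(3-methylbut-2-en-1-yl)phenoxy](tert-butyl)dimethylsilane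
Product: 15 (3R)-7-(allyloxy)-3-[5-(allyloxy)-2,2-dimethyl-2H-chromen-6-yl]-8-(3-methylbut-2-en-1-yl)chroman-2-one, via ortho-quinone methide 14 (not isolated)
Conditions: 7 (1.5 equiv), (5aR,10bS)-5a,10b-dihydro-2-(2,4,6-trimethylphenyl)-4H,6H-indeno[2,1-b]-1,2,4-triazolo[4,3-d]-1,4-oxazinium tetrafluoroborate (15 mol %), CsF (2.5 equiv), 18-crown-6 (1.2 equiv), 4 Å MS, THF, −20 °C
Reagents that add atoms: none
Why: Fluoride removes the silyl group from O1 of 13 and the phenoxide expels bromide to give ortho-quinone methide 14, while the carbene freed from the triazolium salt is acylated by 7 and the acyl azolium is deprotonated to a chiral azolium enolate; the enolate carbon adds to the exocyclic CH2 of 14 (C3–C4 bond) and phenoxide O1 then attacks the acyl azolium carbonyl (O1–C2 bond), releasing the carbene. The closest known reaction type is the carbene-catalysed formal [4+2] annulation of azolium enolates with fluoride-generated ortho-quinone methides to 3,4-dihydrocoumarins. Ring C is closed in a formal hetero-[4+2] mode, that is a Michael addition followed by a 6-exo-trig lactonisation. C3 is set in the C–C bond formation by the catalyst: the aminoindane unit shields one face of the (Z)-enolate, so the quinone methide should approach the open face and give 3R. The step needs C-alkylation to outrun oligomerisation of 14, which the slow release of 14 by sparingly soluble CsF against a standing concentration of enolate should secure; only O1 can be unmasked, because O7 and the ring B oxygen carry fluoride-stable allyl groups. The acidic C3–H of the product is guarded by the low temperature and the weakly basic medium.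

Step 12
Reactants: 15 (3R)-7-(allyloxy)-3-[5-(allyloxy)-2,2-dimethyl-2H-chromen-6-yl]-8-(3-methylbut-2-en-1-yl)chroman-2-one
Product: 16 (3R)-7-(allyloxy)-3-[5-(allyloxy)-2,2-dimethyl-2H-chromen-6-yl]-8-(3-methylbut-2-en-1-yl)chroman-2-ol (mixture of C2 epimers)
Conditions: iBu2AlH (1.2 equiv), CH2Cl2, −78 °C; MeOH, then aq. potassium sodium tartrate; used crude
Reagents that add atoms: none
Why: Partial reduction of the lactone should stop at the lactol because the aluminium hemiacetal is stable at −78 °C, and the neutral work-up leaves C3 untouched.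

Step 13
Reactants: 16 (3R)-7-(allyloxy)-3-[5-(allyloxy)-2,2-dimethyl-2H-chromen-6-yl]-8-(3-methylbut-2-en-1-yl)chroman-2-ol
Product: 17 (3R)-7-(allyloxy)-3-[5-(allyloxy)-2,2-dimethyl-2H-chromen-6-yl]-8-(3-methylbut-2-en-1-yl)chromane
Conditions: Et3SiH (3 equiv), BF3·OEt2 (2 equiv), CH2Cl2, −78 °C to −40 °C
Reagents that add atoms: none
Why: Reductive deoxygenation of the lactol should proceed by ionisation to the cyclic oxocarbenium ion (O1=C2) and fast hydride transfer from the silane, at a temperature where the allyl ethers and the alkenes are inert.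

Step 14
Reactants: 17 (3R)-7-(allyloxy)-3-[5-(allyloxy)-2,2-dimethyl-2H-chromen-6-yl]-8-(3-methylbut-2-en-1-yl)chromane
Product: 18 (3R)-3-(5-hydroxy-2,2-dimethyl-2H-chromen-6-yl)-8-(3-methylbut-2-en-1-yl)chroman-7-ol
Conditions: Pd(PPh3)4 (5 mol %), morpholine, degassed THF, rt
Reagents that add atoms: none
Why: Tsuji–Trost deallylation should free both phenols, since zerovalent palladium ionises only the two unhindered allyl aryl ethers (morpholine takes up the allyl groups) and leaves the prenyl group and the hindered cyclic tertiary allyl ether of the chromene alone.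

Compound list
1 | 2,4-dihydroxybenzaldehyde | O=Cc1ccc(O)cc1O | starting material
2 | 3-methylbut-2-enal | CC(C)=CC=O | starting material
3 | 5-hydroxy-2,2-dimethyl-2H-chromene-6-carbaldehyde | O=Cc1ccc2c(c1O)C=CC(C)(C)O2 | intermediate
4 | 5-(allyloxy)-2,2-dimethyl-2H-chromene-6-carbaldehyde | O=Cc1ccc2c(c1OCC=C)C=CC(C)(C)O2 | intermediate
5 | 2-[5-(allyloxy)-2,2-dimethyl-2H-chromen-6-yl]acetonitrile | N#CCc1ccc2c(c1OCC=C)C=CC(C)(C)O2 | intermediate
6 | 2-[5-(allyloxy)-2,2-dimethyl-2H-chromen-6-yl]acetic acid | OC(=O)Cc1ccc2c(c1OCC=C)C=CC(C)(C)O2 | intermediate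
7 | 2-[5-(allyloxy)-2,2-dimethyl-2H-chromen-6-yl]-1-(1H-imidazol-1-yl)ethan-1-one | O=C(Cc1ccc2c(c1OCC=C)C=CC(C)(C)O2)n1ccnc1 | intermediate
8 | 1-bromo-3-methylbut-2-ene (prenyl bromide) | CC(C)=CCBr | starting material
9 | 2,4-dihydroxy-3-(3-methylbut-2-en-1-yl)benzaldehyde | CC(C)=CCc1c(O)ccc(C=O)c1O | intermediate
10 | 4-(allyloxy)-2-hydroxy-3-(3-methylbut-2-en-1-yl)benzaldehyde | CC(C)=CCc1c(OCC=C)ccc(C=O)c1O | intermediate
11 | 4-(allyloxy)-2-[(tert-butyldimethylsilyl)oxy]-3-(3-methylbut-2-en-1-yl)benzaldehyde | CC(C)=CCc1c(OCC=C)ccc(C=O)c1O[Si](C)(C)C(C)(C)C | intermediate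
12 | {4-(allyloxy)-2-[(tert-butyldimethylsilyl)oxy]-3-(3-methylbut-2-en-1-yl)phenyl}methanol | CC(C)=CCc1c(OCC=C)ccc(CO)c1O[Si](C)(C)C(C)(C)C | intermediate
13 | [3-(allyloxy)-6-(bromomethyl)-2-(3-methylbut-2-en-1-yl)phenoxy](tert-butyl)dimethylsilane | CC(C)=CCc1c(OCC=C)ccc(CBr)c1O[Si](C)(C)C(C)(C)C | intermediate
14 | 3-(allyloxy)-6-methylidene-2-(3-methylbut-2-en-1-yl)cyclohexa-2,4-dien-1-one (ortho-quinone methide, not isolated) | C=C1C=CC(OCC=C)=C(CC=C(C)C)C1=O | intermediate
15 | (3R)-7-(allyloxy)-3-[5-(allyloxy)-2,2-dimethyl-2H-chromen-6-yl]-8-(3-methylbut-2-en-1-yl)chroman-2-one | CC(C)=CCc1c(OCC=C)ccc2c1OC(=O)[C@@H](c1ccc3c(c1OCC=C)C=CC(C)(C)O3)C2 | intermediate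
16 | (3R)-7-(allyloxy)-3-[5-(allyloxy)-2,2-dimethyl-2H-chromen-6-yl]-8-(3-methylbut-2-en-1-yl)chroman-2-ol (C2 epimers) | CC(C)=CCc1c(OCC=C)ccc2c1OC(O)[C@@H](c1ccc3c(c1OCC=C)C=CC(C)(C)O3)C2 | intermediate
17 | (3R)-7-(allyloxy)-3-[5-(allyloxy)-2,2-dimethyl-2H-chromen-6-yl]-8-(3-methylbut-2-en-1-yl)chromane | CC(C)=CCc1c(OCC=C)ccc2c1OC[C@@H](c1ccc3c(c1OCC=C)C=CC(C)(C)O3)C2 | intermediate
18 | (3R)-3-(5-hydroxy-2,2-dimethyl-2H-chromen-6-yl)-8-(3-methylbut-2-en-1-yl)chroman-7-ol | CC(C)=CCc1c(O)ccc2c1OC[C@@H](c1ccc3c(c1O)C=CC(C)(C)O3)C2 | target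

Total step count: 14. Longest linear sequence: 9 steps (steps 1 to 5 or 6 to 10, then 11 to 14).

Steps most likely to fail

Step 11. The quinone methide may oligomerise before the enolate intercepts it, the liberated phenoxide may be O-acylated by 7, and the product may lose enantiopurity by base-mediated enolisation at C3. The fallback sets out from acid 6 and bromide 13 and comes back at lactone 15. Acid 6 would be activated as its pivalic mixed anhydride (PivCl, Et3N, THF, −20 °C) and coupled with the lithium salt of (R)-4-benzyl-2-oxazolidinone (nBuLi) to give (R)-4-benzyl-3-{[5-(allyloxy)-2,2-dimethyl-2H-chromen-6-yl]acetyl}oxazolidin-2-one F1. Its sodium (Z)-enolate (NaN(SiMe3)2, THF, −78 °C) would be alkylated by 13, the benzyl group of the auxiliary shielding one face (Evans alkylation), to give the (2R)-2,3-diarylpropanoyl imide F2. Tetrabutylammonium fluoride buffered with acetic acid (THF, 0 °C) would then free the phenol, which should lactonise onto the imide carbonyl with loss of the auxiliary to give 15, so ring C remains the last ring closed.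

Step 13. The oxocarbenium ion may lose the C3 proton to an enol ether and so erode the stereocenter, and adventitious protic acid may bring about ionic hydrogenation of the electron-rich chromene double bond. The fallback sets out from lactol 16 and comes back at 17. Lactol 16 would be converted with 1,1'-thiocarbonyldiimidazole (DMAP cat., CH2Cl2, rt) into the O-(chroman-2-yl) 1H-imidazole-1-carbothioate F3. Bu3SnH at high concentration with AIBN (toluene, 80 °C) would then replace the C2–O bond by C2–H through the C2 radical (Barton–McCombie deoxygenation), under neutral conditions without a cation or a protic acid.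

Step 6. Alkylation may be poorly site-selective (O- against C-alkylation, C5 against C3, double prenylation). The fallback sets out from 1 and comes back at 9. Selective 4-O-alkylation of 1 with 3-chloro-3-methylbut-1-yne (K2CO3, KI, CuI cat., acetone, 50 °C) would give 2-hydroxy-4-[(2-methylbut-3-yn-2-yl)oxy]benzaldehyde F4. Semihydrogenation (H2, Pd/CaCO3 poisoned with Pb(OAc)2, quinoline, EtOAc) would give 2-hydroxy-4-[(2-methylbut-3-en-2-yl)oxy]benzaldehyde F5. Heating (N,N-diethylaniline, 120 °C) should then bring about an aromatic Claisen rearrangement with allyl inversion to C3, the ortho position favoured by the hydrogen-bonded formyl group, to give 9.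

Further compounds
F1 | step 11 | (R)-4-benzyl-3-{[5-(allyloxy)-2,2-dimethyl-2H-chromen-6-yl]acetyl}oxazolidin-2-one | O=C(Cc1ccc2c(c1OCC=C)C=CC(C)(C)O2)N1[C@H](Cc2ccccc2)COC1=O
F2 | step 11 | (R)-4-benzyl-3-[(2R)-2-[5-(allyloxy)-2,2-dimethyl-2H-chromen-6-yl]-3-{4-(allyloxy)-2-[(tert-butyldimethylsilyl)oxy]-3-(3-methylbut-2-en-1-yl)phenyl}propanoyl]oxazolidin-2-one | O=C([C@H](Cc1ccc(OCC=C)c(CC=C(C)C)c1O[Si](C)(C)C(C)(C)C)c1ccc2c(c1OCC=C)C=CC(C)(C)O2)N1[C@H](Cc2ccccc2)COC1=O
F3 | step 13 | O-{(3R)-7-(allyloxy)-3-[5-(allyloxy)-2,2-dimethyl-2H-chromen-6-yl]-8-(3-methylbut-2-en-1-yl)chroman-2-yl} 1H-imidazole-1-carbothioate | CC(C)=CCc1c(OCC=C)ccc2c1OC(OC(=S)n1ccnc1)[C@@H](c1ccc3c(c1OCC=C)C=CC(C)(C)O3)C2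
F4 | step 6 | 2-hydroxy-4-[(2-methylbut-3-yn-2-yl)oxy]benzaldehyde | C#CC(C)(C)Oc1ccc(C=O)c(O)c1
F5 | step 6 | 2-hydroxy-4-[(2-methylbut-3-en-2-yl)oxy]benzaldehyde | C=CC(C)(C)Oc1ccc(C=O)c(O)c1
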